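# Proposed synthesis of CNP0212960.1 by a furan Diels–Alder reaction with a temporary oxygen bridge

Target: [(1R,5R,6S)-6-(benzoyloxy)-1,5-dihydroxy-2-oxocyclohex-3-en-1-yl]methyl benzoate, compound 16, SMILES O=C(OC[C@]1(O)C(=O)C=C[C@@H](O)[C@@H]1OC(=O)c1ccccc1)c1ccccc1.

## Analysis of the target

Compound 16 is a single six-membered carbocycle, a cyclohex-3-en-2-one. The ring is numbered from the tertiary carbinol C1, which carries the benzoyloxymethyl carbon C7, through the ketone C2, the alkene C3=C4 and the free allylic carbinol C5 to the benzoate carbon C6; the same locants are used for all bicyclic intermediates, in which "the bridge oxygen" is the oxygen that ends as the C1 hydroxyl. The three stereocentres are contiguous, (1R,5R,6S): the hydroxyls on C1 and C5 lie on one face of the ring and the C6 benzoate on the other, so the C6 oxygen is trans to both of its neighbours. The molecule is a γ-hydroxy enone that can lose the C6 benzoate through a dienolate, it contains a tertiary α-ketol, and each benzoate is vicinal to a free hydroxyl, so any free alkoxide invites acyl migration. The difficulty is that the four oxygens on C7, C1, C6 and C5 must end in two different states (two esters, two free alcohols) around a quaternary C1, and that C2 must become the ketone while C5, at the other end of the alkene, stays a carbinol. The strategy rests on the fact that the C1 oxygen and C4 are 1,4 to each other across the ring and that C4 is β to the C2 ketone through C3. An ether bond from the C1 oxygen to C4 is therefore a β-alkoxy ketone that C2 can break by enolising toward C3, leaving exactly the C1 hydroxyl and the C3=C4 alkene. The bridged ketone is a 7-oxabicyclo[2.2.1]heptan-2-one, in which the C5 hydroxyl is exo and the C6 benzoate endo, the pattern left by an exo epoxide opened from the endo face.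

## Retrosynthetic reasoning

**16 back to 13.** The last operation is the one that creates the enone. In 16 the C1–O bond and the C3=C4 double bond are read as the two ends of a broken ether; reconnecting the C1 oxygen to C4 gives the bridged ketone 13, in which C3 is the only enolisable position. Cutting here, and not at a ring C–C bond, replaces the elimination-prone enone by a rigid bicycle with C1 as bridgehead, the C5 hydroxyl exo and the C6 ester endo. The forward reaction must enolise 13 toward C3 and break C4–O without ever forming a free alkoxide beside the two esters; the silyl enol ether 14 and the doubly silylated enone 15 are the intermediates that allow this.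

**13 back to 12.** In 13 the exo C5 hydroxyl and the endo C6 ester are trans across C5–C6, the signature of an epoxide opened with inversion. The C6–O bond is therefore cut to give the exo epoxide 12. The cut is at C6 and not at C5 because in 12 the C2 carbonyl biases exactly this carbon toward substitution, so a group already present solves the regiochemistry. The forward reaction has to deliver the benzoyloxy group to C6 from the endo face under acid catalysis and leave the C7 ester untouched.

**12 back to 9, 8 and 7.** The C2 carbonyl of 12 cannot come directly from a cycloaddition, so it is traced to a carbon bearing a bromine atom and a one-carbon acyl group, the acid 9. The acyl carbon is removed by Curtius rearrangement through 10 and 11, followed by hydrolysis. Acid 9 comes from aldehyde 8 by oxidation, and the epoxide of 8 from the C5=C6 alkene of 7. The epoxide is installed before the ketone is unveiled for two reasons: a strained bicyclic ketone would compete with the alkene for a peroxy-acid type oxidant by ring expansion, and a bicycle without the alkene cannot undergo cycloreversion during the thermal rearrangement.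

**7 back to 3 and 6.** The cyclohexene of 7 consists of a four-carbon unit (C1, C6, C5, C4, joined through the bridge oxygen) and a two-carbon unit (C2, C3). Cutting C1–C2 and C3–C4 gives the 2-substituted furan 3 as diene and the α-bromo enal 6 as dienophile. No other disconnection makes the ring, the bridge and the C1 stereocentre in one operation from achiral compounds. The forward reaction needs a chiral Lewis acid to choose the face and the polarity of both partners to place C2 next to C1.

**3 back to 1 and 2; 6 back to 4.** Compound 3 is the ester of alcohol 1 with acid chloride 2, so the C7 benzoate of 16 is present from the first step and never has to be introduced selectively. Compound 6 is made from 4 by bromination of the alkene, giving 5, and elimination.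

## Alternatives that were turned down

**Alternative 1:** Ferrier carbocyclisation of a branched sugar.
- Disconnection: the C3=C4 alkene is traced to the β-hydroxy ketone A2, and A2 is cut at C3–C4, which leads to the branched methyl hex-5-enopyranoside A1 (the later C2 is its enol ether carbon, the later C4 its anomeric carbon).
- Forward key step: catalytic Hg(OCOCF3)2 in aqueous acetone hydrates the exocyclic enol ether of A1; the hemiacetal collapses to a C2 ketone with a mercurated C3 and a C4 aldehyde, and an intramolecular aldol addition closes the ring to A2.
- For it: C5 and C6 come from the chiral pool with certainty, the new C4 carbinol is eliminated afterwards so its configuration does not matter, and the endgame from A2 is short (dehydration, removal of the 4-methoxybenzyl ether).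
- Against it: A1 needs a quaternary centre at the carbon that becomes C1, carrying a free tertiary hydroxyl and the benzoyloxymethyl group with defined configuration, directly beside the enol ether. Building that branch on a pyranoside together with three differentiated oxygens should take on the order of ten or more operations, the free tertiary hydroxyl next to two benzoates is a migration hazard throughout, and a mercury salt is needed.
- Comparison: on the configuration of C5 and C6 this route is stronger than the chosen one, which depends on face and site selectivity in a bicycle. The chosen route offers in its place a target reached in eight steps from three commodity chemicals, with C1 set catalytically.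

**Alternative 2:** Singlet-oxygen endoperoxide across C2 and C5.
- Disconnection: both the C2 and C5 oxygens are traced to one molecule of dioxygen; 16 comes from the endoperoxide A4 by base-induced Kornblum–DeLaMare rearrangement, and A4 from the cyclohexadienol A3.
- Forward key step: sensitised photo-oxygenation (O2, light, tetraphenylporphyrin) adds singlet oxygen across C2 and C5 of A3 on the face of the C1 hydroxyl, anti to the C6 benzoate, giving A4.
- For it: from A3 the target is two steps away, the hydroxyl-directed and ester-avoiding approach of the oxidant should give the right C5 configuration, and the sequence mirrors a plausible biogenesis. On step count after the diene it beats the chosen route.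
- Against it: A3 is a 1-hydroxycyclohexa-2,4-diene that aromatises by loss of water or of benzoic acid, and no short enantioselective entry to its trans C1/C6 arrangement with a quaternary C1 is apparent. The rearrangement of A4 must remove the bridgehead hydrogen at C2, which is flanked by the quaternary C1, in preference to the more accessible one at C5; the isomeric enone with the ketone at C5 is the likelier outcome.
- Comparison: the chosen route fixes which carbon becomes the ketone by construction, because C2 is the carbon that carries the masked carbonyl from the cycloaddition, and its precursors are stable.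

**Alternative 3:** Silicon-tethered hydroxymethyl delivery onto a conduritol ketone.
- Disconnection: the C1–C7 bond is cut; 16 is traced through oxidation of the C–Si bond to the oxasilolane A6 and from there to the α,α′-dioxygenated ketone A5 carrying a (bromomethyl)dimethylsilyl ether on the C6 oxygen.
- Forward key step: SmI2 in THF reduces the C–Br bond of A5 and the α-silyl carbanion adds to the C1 ketone on the face of the tether, closing the cis-fused five-membered ring of A6.
- For it: intramolecular delivery ties the configuration of C1 to that of C6 by ring fusion, which is at least as secure as catalyst control of C1 in the chosen route, and enantiopure conduritol building blocks exist.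
- Against it: samarium diiodide readily cleaves C–O bonds α to a ketone through the ketyl, and A5 has two of them, one being the tether itself. After oxidation of the C–Si bond the route still has to benzoylate two of three hydroxyls, remove two identical 4-methoxybenzyl ethers and then oxidise C2 but not C5, although both are secondary allylic alcohols; that calls for a different protecting-group pattern and more steps.
- Comparison: the chosen route is shorter and delivers C2 as a ketone and C5 as an alcohol without any differentiation step.

Key step: step 3

Assumption: the oxazaborolidinone made from N-(4-methylphenylsulfonyl)-(S)-tryptophan is taken to leave open the face of bound 6 that gives the (2R)-bromo aldehyde, the sense known for this catalyst with cyclopentadiene; if the sense were opposite, the catalyst from (R)-tryptophan would be used with no other change.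

## Route

Step 1
Reactants: 1 furfuryl alcohol; 2 benzoyl chloride
Product: 3 furan-2-ylmethyl benzoate
Conditions: Et3N, 4-(dimethylamino)pyridine (cat.), CH2Cl2, 0 °C to rt
Reagents that add atoms: none
Why: Nucleophilic acyl substitution (base-mediated O-acylation) of a primary alcohol; the basic medium protects the acid-sensitive furan.

Step 2
Reactants: 4 acrolein
Product: 6 2-bromoacrolein, via 2,3-dibromopropanal 5 (not isolated)
Conditions: Br2, CH2Cl2, −78 to 0 °C; then Et3N, 0 °C; distilled at reduced pressure and kept cold
Reagents that add atoms: bromine, BrBr
Why: Electrophilic addition of bromine to the alkene gives 5, and the amine removes the acidic α-hydrogen so that the β-bromide leaves (E1cB dehydrobromination), which is the standard preparation of this enal.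

Step 3
Reactants: 3 furan-2-ylmethyl benzoate; 6 2-bromoacrolein
Product: 7 [(1S,2R,4R)-2-bromo-2-formyl-7-oxabicyclo[2.2.1]hept-5-en-1-yl]methyl benzoate (formyl exo; bromine endo)
Conditions: (S)-2-butyl-4-(1H-indol-3-ylmethyl)-3-(4-methylphenylsulfonyl)-1,3,2-oxazaborolidin-5-one (10–20 mol %, made beforehand from N-(4-methylphenylsulfonyl)-(S)-tryptophan and BuB(OH)2), 6 in excess, CH2Cl2, −78 °C; cold filtration through silica, used at once
Reagents that add atoms: none
Why: The aldehyde oxygen of 6 binds to boron, which lowers the LUMO of the s-cis enal and lets the indole ring cover one of its faces, so that 3 adds to the open face in a concerted but asynchronous normal-demand [4+2] cycloaddition; the closest known cases are the same catalysed Diels–Alder reactions of furan itself and of cyclopentadiene with 2-haloacroleins. The one new ring, the cyclohexene C1–C6, closes by this intermolecular suprafacial [4+2] addition and, with the furan oxygen across it, forms the 7-oxabicyclo[2.2.1]heptene. The bond from the unsubstituted furan α-carbon to the CH2 terminus of 6 runs ahead, because that furan carbon has the largest HOMO coefficient and the CH2 carbon the largest LUMO coefficient, and the charge that builds at the other furan terminus is supported by the ring oxygen and the attached carbon; this puts C2 next to the substituted bridgehead C1. C2 is set by the enal face that the catalyst leaves open, and C1 and C4 are then set together by the preference of the α-bromine for the endo position, which places the formyl group exo; C2 is erased later. The step needs face selectivity (catalyst), regioselectivity (polarisation of the 2-substituted furan), exo-formyl selectivity (α-substituent) and cycloaddition in preference to conjugate addition with rearomatisation (low temperature and a weak, aldehyde-selective Lewis acid). The ester of 3 is a poorer Lewis base than the aldehyde and should not be ionised by the boron centre at −78 °C. The adduct can revert to its components, so it is kept cold and carried on immediately.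

Step 4
Reactants: 7 [(1S,2R,4R)-2-bromo-2-formyl-7-oxabicyclo[2.2.1]hept-5-en-1-yl]methyl benzoate
Product: 8 [(1R,2R,4R,5R,6R)-2-bromo-5,6-epoxy-2-formyl-7-oxabicyclo[2.2.1]heptan-1-yl]methyl benzoate (epoxide exo)
Conditions: dimethyldioxirane (acetone solution), CH2Cl2, −20 to 0 °C
Reagents that add atoms: dimethyldioxirane, CC1(C)OO1
Why: Concerted oxygen transfer from the dioxirane to the strained alkene (dioxirane epoxidation) from the exo face, since the endo face is blocked by the endo bromine on C2 and the endo hydrogen on C3; this sets C5 and C6. Saturating C5=C6 makes cycloreversion impossible, and any aldehyde oxidised here converges on 9 in step 5.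

Step 5
Reactants: 8 [(1R,2R,4R,5R,6R)-2-bromo-5,6-epoxy-2-formyl-7-oxabicyclo[2.2.1]heptan-1-yl]methyl benzoate
Product: 9 (1R,2R,4R,5R,6R)-1-(benzoyloxymethyl)-2-bromo-5,6-epoxy-7-oxabicyclo[2.2.1]heptane-2-carboxylic acid
Conditions: NaClO2, NaH2PO4, 2-methyl-2-butene, t-BuOH–H2O, 0 °C to rt
Reagents that add atoms: sodium chlorite, [Na+].[O-]Cl=O
Why: Pinnick oxidation of a hindered, non-enolisable aldehyde; the weakly acidic buffer leaves the benzoate, the tertiary bromide and the epoxide alone, and the alkene scavenger removes hypochlorite.

Step 6
Reactants: 9 (1R,2R,4R,5R,6R)-1-(benzoyloxymethyl)-2-bromo-5,6-epoxy-7-oxabicyclo[2.2.1]heptane-2-carboxylic acid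
Product: 12 [(1R,4R,5R,6R)-5,6-epoxy-2-oxo-7-oxabicyclo[2.2.1]heptan-1-yl]methyl benzoate, via acyl azide 10 (not isolated), via bromo isocyanate 11 (not isolated)
Conditions: (PhO)2P(O)N3, Et3N, toluene, rt then 80 °C; then AcOH–NaOAc, H2O–THF, 50 °C
Reagents that add atoms: water, O
Why: Curtius rearrangement of the α-bromo acyl azide gives the α-bromo isocyanate; water then gives the carbamic acid, which loses CO2, and the α-bromo amine expels bromide to an iminium ion that hydrolyses to the ketone (the classical unmasking of an α-halo acid as a ketone). The acetate buffer keeps the liberated HBr from opening the epoxide, the ester is untouched, and without an alkene the heating cannot cause cycloreversion.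

Step 7
Reactants: 12 [(1R,4R,5R,6R)-5,6-epoxy-2-oxo-7-oxabicyclo[2.2.1]heptan-1-yl]methyl benzoate
Product: 13 [(1R,4R,5R,6S)-6-(benzoyloxy)-5-hydroxy-2-oxo-7-oxabicyclo[2.2.1]heptan-1-yl]methyl benzoate (5-hydroxyl exo; 6-benzoate endo)
Conditions: PhCO2H (excess), CF3SO3H (cat.), CH2Cl2, 0 °C to rt
Reagents that add atoms: benzoic acid, OC(=O)c1ccccc1
Why: Acid-catalysed epoxide acidolysis of a 5,6-exo-epoxy-7-oxabicyclo[2.2.1]heptan-2-one: the protonated epoxide opens at C6 because positive charge there is stabilised through the C1–C2 bond by the carbonyl lone pair (the ketone acting as a homoconjugated donor), and because the endo side of C6 faces the flat carbonyl carbon whereas that of C5 faces the endo hydrogen of C3. The nucleophile enters anti to the epoxide oxygen, so the C6 benzoate is endo (6S) and the C5 hydroxyl stays exo (5R); the trans arrangement on the rigid bicycle prevents acyl migration.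

Step 8
Reactants: 13 [(1R,4R,5R,6S)-6-(benzoyloxy)-5-hydroxy-2-oxo-7-oxabicyclo[2.2.1]heptan-1-yl]methyl benzoate
Product: 16 [(1R,5R,6S)-6-(benzoyloxy)-1,5-dihydroxy-2-oxocyclohex-3-en-1-yl]methyl benzoate (the target), via silyl enol ether 14 (not isolated), via bis(trimethylsilyl) ether 15 (not isolated)
Conditions: Me3SiOSO2CF3, Et3N, CH2Cl2, 0 °C to rt; then 1 M HCl, THF, 0 °C
Reagents that add atoms: none
Why: Silylation of the C5 hydroxyl and soft enolisation toward C3, the only enolisable position, give 14; silyl triflate on the bridge oxygen turns it into a leaving group and the enol ether expels it from C4 (E1cB-type β-elimination, the known silyl-triflate opening of 7-oxabicyclo[2.2.1]heptan-2-ones), forming C3=C4 and leaving the oxygen on C1 as a silyl ether. No free alkoxide appears beside the esters, no stereocentre is touched, and dilute acid removes both silyl groups.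

## Compound list

1 | furfuryl alcohol (furan-2-ylmethanol) | OCc1ccco1 | starting material
2 | benzoyl chloride | O=C(Cl)c1ccccc1 | starting material
3 | furan-2-ylmethyl benzoate | O=C(OCc1ccco1)c1ccccc1 | intermediate
4 | acrolein | C=CC=O | starting material
5 | 2,3-dibromopropanal (racemic) | O=CC(Br)CBr | intermediate
6 | 2-bromoacrolein | C=C(Br)C=O | intermediate
7 | [(1S,2R,4R)-2-bromo-2-formyl-7-oxabicyclo[2.2.1]hept-5-en-1-yl]methyl benzoate | O=C(c1ccccc1)OC[C@]1(O2)[C@@](Br)(C=O)C[C@@H]2C=C1 | intermediate
8 | [(1R,2R,4R,5R,6R)-2-bromo-5,6-epoxy-2-formyl-7-oxabicyclo[2.2.1]heptan-1-yl]methyl benzoate | O=C(c1ccccc1)OC[C@]1(O2)[C@@](Br)(C=O)C[C@@H]2[C@H]3O[C@@H]13 | intermediate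
9 | (1R,2R,4R,5R,6R)-1-(benzoyloxymethyl)-2-bromo-5,6-epoxy-7-oxabicyclo[2.2.1]heptane-2-carboxylic acid | O=C(c1ccccc1)OC[C@]1(O2)[C@@](Br)(C(=O)O)C[C@@H]2[C@H]3O[C@@H]13 | intermediate
10 | (1R,2R,4R,5R,6R)-1-(benzoyloxymethyl)-2-bromo-5,6-epoxy-7-oxabicyclo[2.2.1]heptane-2-carbonyl azide | O=C(c1ccccc1)OC[C@]1(O2)[C@@](Br)(C(=O)N=[N+]=[N-])C[C@@H]2[C@H]3O[C@@H]13 | intermediate
11 | [(1R,2R,4R,5R,6R)-2-bromo-5,6-epoxy-2-isocyanato-7-oxabicyclo[2.2.1]heptan-1-yl]methyl benzoate | O=C(c1ccccc1)OC[C@]1(O2)[C@@](Br)(N=C=O)C[C@@H]2[C@H]3O[C@@H]13 | intermediate
12 | [(1R,4R,5R,6R)-5,6-epoxy-2-oxo-7-oxabicyclo[2.2.1]heptan-1-yl]methyl benzoate | O=C(c1ccccc1)OC[C@]1(O2)C(=O)C[C@@H]2[C@H]3O[C@@H]13 | intermediate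
13 | [(1R,4R,5R,6S)-6-(benzoyloxy)-5-hydroxy-2-oxo-7-oxabicyclo[2.2.1]heptan-1-yl]methyl benzoate | O=C(c1ccccc1)OC[C@]1(O2)C(=O)C[C@@H]2[C@@H](O)[C@@H]1OC(=O)c1ccccc1 | intermediate
14 | [(1R,4R,5R,6S)-6-(benzoyloxy)-2,5-bis(trimethylsilyloxy)-7-oxabicyclo[2.2.1]hept-2-en-1-yl]methyl benzoate | O=C(c1ccccc1)OC[C@]1(O2)C(O[Si](C)(C)C)=C[C@@H]2[C@@H](O[Si](C)(C)C)[C@@H]1OC(=O)c1ccccc1 | intermediate
15 | [(1R,5R,6S)-6-(benzoyloxy)-2-oxo-1,5-bis(trimethylsilyloxy)cyclohex-3-en-1-yl]methyl benzoate | O=C(OC[C@]1(O[Si](C)(C)C)C(=O)C=C[C@@H](O[Si](C)(C)C)[C@@H]1OC(=O)c1ccccc1)c1ccccc1 | intermediate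
16 | [(1R,5R,6S)-6-(benzoyloxy)-1,5-dihydroxy-2-oxocyclohex-3-en-1-yl]methyl benzoate | O=C(OC[C@]1(O)C(=O)C=C[C@@H](O)[C@@H]1OC(=O)c1ccccc1)c1ccccc1 | target

## Step count and least certain steps

Total step count: 8. Longest linear sequence: 7 steps (steps 1, 3, 4, 5, 6, 7 and 8, from furfuryl alcohol); step 2 is a one-step side branch.

**Step 3 (key step).**
- What may go wrong: conjugate addition of the free furan α-position to the activated enal with rearomatisation instead of ring closure; cycloreversion of the adduct on warming; or weaker face or site selectivity than with unsubstituted furan, because the furan substituent lies close to the catalyst.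
- Fallback: it sets out from 3 and 6 and returns at 9. The two are combined without any Lewis acid under high pressure (CH2Cl2, about 12 kbar, rt), which removes the ionic conjugate-addition channel and gives the adduct as a racemate, 7 together with its mirror image F1. The racemate is taken through steps 4 and 5, giving 8 with its mirror image F2 and then 9 with its mirror image F3. The acid is resolved by crystallisation of the (R)-1-phenylethylammonium salt F4 (or the salt of the (S)-amine, whichever crystallises with 9), and acidification releases 9.

**Step 7.**
- What may go wrong: slow capture of the opening epoxide by the weak nucleophile, which would leave room for a 1,2-shift of the acyl carbon from C1 to C6, for interception of C6 by the carbonyl oxygen of the C7 benzoate, or for attack at C5.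
- Fallback: it sets out from 12 and returns at 13. Hydrolysis with the smaller nucleophile water (HClO4 cat., H2O–THF) gives the trans-diol F5. The less hindered exo hydroxyl on C5 is silylated selectively (t-BuMe2SiCl, imidazole, DMF) to F6, the endo hydroxyl on C6 is benzoylated with 2 (pyridine, 4-(dimethylamino)pyridine) to F7, and HF·pyridine removes the silyl group to give 13.

**Step 6.**
- What may go wrong: sluggish activation of the hindered acid between two fully substituted carbons; displacement of bromide by the carboxylate (α-lactone formation) under amine and heat; or opening of the epoxide by bromide during hydrolysis.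
- Fallback: it sets out from 9 and returns at 12, using the α-lactone pathway on purpose. Ag2O in aqueous acetone converts 9 into the α-hydroxy acid F8 (the configuration at C2 is immaterial), and Pb(OAc)4 in CH2Cl2 cleaves F8 by oxidative decarboxylation to 12.

**Step 8.**
- What may go wrong: a second enolisation at C5 of the freshly formed enone with loss of the C6 benzoate and aromatisation, incomplete ring opening of 14, or acyl migration during desilylation.
- Fallback: it sets out from 13 and returns at 16. The C5 hydroxyl is first capped as the triethylsilyl ether F9 (Et3SiCl, imidazole). The lithium enolate is then generated with LiN(SiMe3)2 in THF at −78 °C in the presence of Me3SiCl, so that the expelled C1 alkoxide is silylated as it forms, giving the enone F10. HF·pyridine removes both silyl groups to give 16.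

**Step 4.**
- What may go wrong: loss of 7 by cycloreversion before the alkene is oxidised.
- Fallback: it sets out from 7 in the cycloaddition pot and returns at 8. NaBH4 in MeOH is added at −78 °C to give the bromohydrin F11, which no longer contains an activated dienophile unit and should be stable to cycloreversion. Epoxidation with 3-chloroperbenzoic acid (CH2Cl2, rt) gives the exo epoxide F12, and Dess–Martin periodinane re-oxidises the primary alcohol to 8.

## Further compounds

F1 | step 3 | [(1R,2S,4S)-2-bromo-2-formyl-7-oxabicyclo[2.2.1]hept-5-en-1-yl]methyl benzoate (mirror image of 7) | O=C(c1ccccc1)OC[C@@]1(O2)[C@](Br)(C=O)C[C@H]2C=C1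
F2 | step 3 | [(1S,2S,4S,5S,6S)-2-bromo-5,6-epoxy-2-formyl-7-oxabicyclo[2.2.1]heptan-1-yl]methyl benzoate (mirror image of 8) | O=C(c1ccccc1)OC[C@@]1(O2)[C@](Br)(C=O)C[C@H]2[C@@H]3O[C@H]13
F3 | step 3 | (1S,2S,4S,5S,6S)-1-(benzoyloxymethyl)-2-bromo-5,6-epoxy-7-oxabicyclo[2.2.1]heptane-2-carboxylic acid (mirror image of 9) | O=C(c1ccccc1)OC[C@@]1(O2)[C@](Br)(C(=O)O)C[C@H]2[C@@H]3O[C@H]13
F4 | step 3 | (R)-1-phenylethylammonium salt of 9 | O=C(c1ccccc1)OC[C@]1(O2)[C@@](Br)(C(=O)[O-])C[C@@H]2[C@H]3O[C@@H]13.C[C@@H]([NH3+])c1ccccc1
F5 | step 7 | [(1R,4R,5S,6S)-5,6-dihydroxy-2-oxo-7-oxabicyclo[2.2.1]heptan-1-yl]methyl benzoate (5-hydroxyl exo; 6-hydroxyl endo) | O=C(c1ccccc1)OC[C@]1(O2)C(=O)C[C@@H]2[C@@H](O)[C@@H]1O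
F6 | step 7 | 5-O-(tert-butyldimethylsilyl) ether of F5 | O=C(c1ccccc1)OC[C@]1(O2)C(=O)C[C@@H]2[C@@H](O[Si](C)(C)C(C)(C)C)[C@@H]1O
F7 | step 7 | 5-O-(tert-butyldimethylsilyl) ether of 13 | O=C(c1ccccc1)OC[C@]1(O2)C(=O)C[C@@H]2[C@@H](O[Si](C)(C)C(C)(C)C)[C@@H]1OC(=O)c1ccccc1
F8 | step 6 | (1R,2R,4R,5R,6R)-1-(benzoyloxymethyl)-5,6-epoxy-2-hydroxy-7-oxabicyclo[2.2.1]heptane-2-carboxylic acid | O=C(c1ccccc1)OC[C@]1(O2)[C@@](O)(C(=O)O)C[C@@H]2[C@H]3O[C@@H]13
F9 | step 8 | 5-O-(triethylsilyl) ether of 13 | O=C(c1ccccc1)OC[C@]1(O2)C(=O)C[C@@H]2[C@@H](O[Si](CC)(CC)CC)[C@@H]1OC(=O)c1ccccc1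
F10 | step 8 | [(1R,5R,6S)-6-(benzoyloxy)-2-oxo-5-(triethylsilyloxy)-1-(trimethylsilyloxy)cyclohex-3-en-1-yl]methyl benzoate | O=C(OC[C@]1(O[Si](C)(C)C)C(=O)C=C[C@@H](O[Si](CC)(CC)CC)[C@@H]1OC(=O)c1ccccc1)c1ccccc1
F11 | step 4 | [(1S,2S,4R)-2-bromo-2-(hydroxymethyl)-7-oxabicyclo[2.2.1]hept-5-en-1-yl]methyl benzoate (hydroxymethyl exo) | O=C(c1ccccc1)OC[C@]1(O2)[C@@](Br)(CO)C[C@@H]2C=C1
F12 | step 4 | [(1R,2S,4R,5R,6R)-2-bromo-5,6-epoxy-2-(hydroxymethyl)-7-oxabicyclo[2.2.1]heptan-1-yl]methyl benzoate (epoxide exo) | O=C(c1ccccc1)OC[C@]1(O2)[C@@](Br)(CO)C[C@@H]2[C@H]3O[C@@H]13
A1 | alternative 1 | methyl 3-O-benzoyl-4-C-(benzoyloxymethyl)-6-deoxy-2-O-(4-methoxybenzyl)hex-5-enopyranoside (one anomer shown) | O=C(c1ccccc1)OC[C@]1(O)C(=C)O[C@H](OC)[C@@H](OCc2ccc(OC)cc2)[C@@H]1OC(=O)c1ccccc1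
A2 | alternative 1 | [6-(benzoyloxy)-1,4-dihydroxy-5-(4-methoxybenzyloxy)-2-oxocyclohexyl]methyl benzoate (one C4 epimer shown) | O=C(c1ccccc1)OC[C@]1(O)C(=O)C[C@H](O)[C@@H](OCc2ccc(OC)cc2)[C@@H]1OC(=O)c1ccccc1
A3 | alternative 2 | [6-(benzoyloxy)-1-hydroxycyclohexa-2,4-dien-1-yl]methyl benzoate (hydroxyl and benzoate trans) | O=C(c1ccccc1)OC[C@]1(O)C=CC=C[C@@H]1OC(=O)c1ccccc1
A4 | alternative 2 | [8-(benzoyloxy)-7-hydroxy-2,3-dioxabicyclo[2.2.2]oct-5-en-7-yl]methyl benzoate (peroxide bridge syn to the hydroxyl) | O=C(c1ccccc1)OC[C@]1(O)[C@@H]2C=C[C@@H](OO2)[C@@H]1OC(=O)c1ccccc1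
A5 | alternative 3 | 6-[(bromomethyl)dimethylsilyloxy]-2,5-bis(4-methoxybenzyloxy)cyclohex-3-en-1-one | O=C1[C@H](OCc2ccc(OC)cc2)C=C[C@@H](OCc2ccc(OC)cc2)[C@@H]1O[Si](C)(C)CBr
A6 | alternative 3 | cis-fused 2,2-dimethyl-1,2-oxasilolane on the cyclohexene, with the tertiary C1 hydroxyl and two 4-methoxybenzyl ethers | O[C@@]1(C[Si](C)(C)O2)[C@H](OCc3ccc(OC)cc3)C=C[C@@H](OCc3ccc(OC)cc3)[C@@H]12
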